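## Retrosynthetic overview

1. The trisubstituted oxirane is installed last, by reagent-controlled Shi epoxidation of the E-alkene.
2. The trans-α-methyl-γ-lactone is cut at its ring CH2–CH(CH3) bond and its ester C–O bond, giving a terminal (R)-epoxide plus a propionyl unit (new isothiourea-catalysed [3+2] annulation).
3. The aryl ether comes from a Mitsunobu coupling of the intact coumarin phenol with an allylic epoxy alcohol.
4. The epoxy alcohol comes from organocatalytic α-chlorination of the C6 aldehyde made by selective ozonolysis of geranyl acetate, which supplies the E-alkene.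
5. Ring order: terminal oxirane → γ-lactone → trisubstituted oxirane; the coumarin is bought.

Assumption: geranyl acetate, hydrangetin (7-hydroxy-8-methoxycoumarin) and both antipodes of the named organocatalysts are purchasable; side-chain carbons are called C1' (OCH2) to C8' (lactone C=O).

## Route

Step 1
Reactants: 1 geranyl acetate [(2E)-3,7-dimethylocta-2,6-dien-1-yl acetate]
Product: 3 (2E)-3-methyl-6-oxohex-2-en-1-yl acetate, via ozonide 2 (not isolated)
Conditions: O3 (1.0 equiv, Sudan Red 7B end-point), CH2Cl2, −78 °C; PPh3, −78 °C → rt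
Reagents that add atoms: ozone, [O-][O+]=O
Why: Criegee ozonolysis with reductive work-up; the electron-rich 6,7-alkene reacts far faster than the 2,3-alkene deactivated by the allylic acetate, so only the distal olefin is cleaved and no stereocentre is formed.

Step 2
Reactants: 3 (2E)-3-methyl-6-oxohex-2-en-1-yl acetate
Product: 6 (2E)-3-methyl-4-[(2R)-oxiran-2-yl]but-2-en-1-ol, via chloroaldehyde 4 (not isolated), via chlorohydrin 5 (not isolated)
Conditions: (2R,5R)-2,5-diphenylpyrrolidine (10 mol%), NCS, CH2Cl2, −20 °C → rt; NaBH4, MeOH, 0 °C; KOH, EtOH–H2O, rt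
Reagents that add atoms: none
Why: Organocatalytic enamine α-chlorination sets the first stereocentre: a phenyl group of the amine shields one face of the (E)-enamine, so NCS chlorinates the open face to give C5' as (S) (sense assigned from the enamine shielding model, to be confirmed on 6; the (2S,5S) amine is the switch). NaBH4 then fixes the labile centre, and KOH closes the oxirane by intramolecular SN2 with inversion to (R) while saponifying the acetate; the chlorine introduced by NCS leaves again as chloride.

Step 3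
Reactants: 6 (2E)-3-methyl-4-[(2R)-oxiran-2-yl]but-2-en-1-ol; 7 hydrangetin (7-hydroxy-8-methoxy-2H-chromen-2-one)
Product: 8 8-methoxy-7-{[(2E)-3-methyl-4-[(2R)-oxiran-2-yl]but-2-en-1-yl]oxy}-2H-chromen-2-one
Conditions: PPh3, DIAD, THF, 0 °C → rt
Reagents that add atoms: none
Why: Mitsunobu etherification; the acidic coumarin phenol displaces the primary allylic oxyphosphonium by SN2 under neutral conditions, leaving the E-alkene, the oxirane and C5' untouched.

Step 4
Reactants: 8 8-methoxy-7-{[(2E)-3-methyl-4-[(2R)-oxiran-2-yl]but-2-en-1-yl]oxy}-2H-chromen-2-one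
Product: 9 8-methoxy-7-{[(2E)-3-methyl-4-[(2S,4R)-4-methyl-5-oxooxolan-2-yl]but-2-en-1-yl]oxy}-2H-chromen-2-one
Conditions: (EtCO)2O (2 equiv), (2R,3S)-HyperBTM [(2R,3S)-3-isopropyl-2-phenyl-3,4-dihydro-2H-benzo[4,5]thiazolo[3,2-a]pyrimidine, 10 mol%], LiClO4 (1 equiv), iPr2NEt, CH2Cl2–Et2O, 0 °C → rt
Reagents that add atoms: propionic anhydride, CCC(=O)OC(=O)CC
Why: Proposed new method: a formal [3+2] annulation in which the isothiourea is N-acylated by the anhydride and deprotonated to a (Z)-C1-ammonium enolate held planar by the 1,5-O···S contact; the Li+-activated terminal epoxide is opened by SN2 at its CH2 carbon (C5' untouched, so the (R)-oxirane carbon becomes the (S)-lactone carbon) on the enolate face opposite the catalyst phenyl group, which sets C7' as (R) under catalyst control (the (2R,3S) catalyst is chosen on this model for Si-face attack, its antipode being the switch), and the γ-alkoxide then lactonises onto the acyl isothiouronium to release the catalyst; the closest known reactions are the isothiourea-catalysed Michael addition–lactonisation of C1-ammonium enolates, the cinchona-amine/LiClO4 ketene–aldehyde cycloaddition and the LiClO4-promoted opening of epoxides by enolates, but an ammonium enolate has not yet been alkylated by an epoxide.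

Step 5
Reactants: 9 8-methoxy-7-{[(2E)-3-methyl-4-[(2S,4R)-4-methyl-5-oxooxolan-2-yl]but-2-en-1-yl]oxy}-2H-chromen-2-one
Product: 10 8-methoxy-7-{[(2R,3R)-3-methyl-3-{[(2S,4R)-4-methyl-5-oxooxolan-2-yl]methyl}oxiran-2-yl]methoxy}-2H-chromen-2-one
Conditions: D-fructose-derived Shi ketone (30 mol%), Oxone (2KHSO5·KHSO4·K2SO4), K2CO3, Bu4NHSO4, MeCN–CH2(OMe)2 / aq. Na2B4O7 buffer (pH 10.5), −10 → 0 °C, 2 h
Reagents that add atoms: potassium peroxymonosulfate (active salt of Oxone), [K+].[O-]S(=O)(=O)OO
Why: Shi asymmetric epoxidation; the chiral dioxirane transfers oxygen through a spiro transition state to the face of the E-trisubstituted alkene that gives the (2'R,3'R)-oxirane (the same sense as the (R,R)-epoxides obtained from trans-alkenes with this ketone), the remote lactone centres exert no influence, and the electron-poor coumarin C3=C4 bond is not oxidised.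

## Compound list

1 | geranyl acetate, (2E)-3,7-dimethylocta-2,6-dien-1-yl acetate | CC(=O)OC/C=C(\C)CCC=C(C)C | starting material
2 | (2E)-5-(5,5-dimethyl-1,2,4-trioxolan-3-yl)-3-methylpent-2-en-1-yl acetate (ozonide) | CC(=O)OC/C=C(\C)CCC1OOC(C)(C)O1 | intermediate
3 | (2E)-3-methyl-6-oxohex-2-en-1-yl acetate | CC(=O)OC/C=C(\C)CCC=O | intermediate
4 | (2E,5S)-5-chloro-3-methyl-6-oxohex-2-en-1-yl acetate | CC(=O)OC/C=C(\C)C[C@H](Cl)C=O | intermediate
5 | (2E,5S)-5-chloro-6-hydroxy-3-methylhex-2-en-1-yl acetate | CC(=O)OC/C=C(\C)C[C@H](Cl)CO | intermediate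
6 | (2E)-3-methyl-4-[(2R)-oxiran-2-yl]but-2-en-1-ol | OC/C=C(\C)C[C@@H]1CO1 | intermediate
7 | hydrangetin, 7-hydroxy-8-methoxy-2H-chromen-2-one | COc1c(O)ccc2ccc(=O)oc12 | starting material
8 | 8-methoxy-7-{[(2E)-3-methyl-4-[(2R)-oxiran-2-yl]but-2-en-1-yl]oxy}-2H-chromen-2-one | COc1c(OC/C=C(\C)C[C@@H]2CO2)ccc2ccc(=O)oc12 | intermediate
9 | 8-methoxy-7-{[(2E)-3-methyl-4-[(2S,4R)-4-methyl-5-oxooxolan-2-yl]but-2-en-1-yl]oxy}-2H-chromen-2-one | COc1c(OC/C=C(\C)C[C@@H]2C[C@@H](C)C(=O)O2)ccc2ccc(=O)oc12 | intermediate
10 | 8-methoxy-7-{[(2R,3R)-3-methyl-3-{[(2S,4R)-4-methyl-5-oxooxolan-2-yl]methyl}oxiran-2-yl]methoxy}-2H-chromen-2-one | COc1c(OC[C@H]2O[C@]2(C)C[C@@H]2C[C@@H](C)C(=O)O2)ccc2ccc(=O)oc12 | target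

## Step count and risks

Total step count: 5. Longest linear sequence: 5 (1 → 3 → 6 → 8 → 9 → 10); hydrangetin 7 enters unchanged at step 3.

Steps most likely to fail:

Step 4 (the proposed new annulation). The ammonium enolate may be too weak a nucleophile for an epoxide, propionate may open the epoxide instead, and catalyst control at C7' is unproven. The fallback uses known chemistry, sets out from 6 and comes back at 9. Compound 6, as its lithium alkoxide (n-BuLi), is opened at the terminal carbon by dilithioacetate (AcOH, 2 LiN(iPr)2, THF, 0 → 45 °C) and the hydroxy acid is lactonised on acidic work-up (TsOH, toluene) to (5S)-5-[(2E)-4-hydroxy-2-methylbut-2-en-1-yl]oxolan-2-one F1. Its dianion (2.2 equiv LiN(iPr)2, THF, −78 °C) is methylated with MeI anti to the ring substituent to give (3R,5S)-5-[(2E)-4-hydroxy-2-methylbut-2-en-1-yl]-3-methyloxolan-2-one F2 (trans favoured, typically about 10:1, separable). Mitsunobu coupling of this alcohol with 7 (PPh3, DIAD, THF) gives 9.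

Step 2 (one-pot chlorination, reduction, ring closure). The α-chloroaldehyde can racemise, and 6 is small and water-soluble. The fallback sets out from 3 and comes back at 6. L-Proline-catalysed α-aminoxylation with nitrosobenzene followed by NaBH4 gives (2E,5R)-6-hydroxy-3-methyl-5-[(phenylamino)oxy]hex-2-en-1-yl acetate F3. N–O cleavage (Zn, AcOH) gives (2E,5R)-5,6-dihydroxy-3-methylhex-2-en-1-yl acetate F4. Selective sulfonylation of the primary hydroxyl (2,4,6-triisopropylbenzenesulfonyl chloride, pyridine) gives (2E,5R)-5-hydroxy-3-methyl-6-{[2,4,6-tri(propan-2-yl)benzenesulfonyl]oxy}hex-2-en-1-yl acetate F5. K2CO3 in MeOH then closes the oxirane with retention at C5' and removes the acetate to give 6.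

Step 5 (Shi epoxidation). The γ-lactone and the coumarin may hydrolyse at pH 10.5, and the allylic-ether alkene may react slowly. The fallback sets out from 6 and comes back at 10. The hydroxy lactone F2 is made from 6 by way of F1 exactly as in the fallback for step 4. Sharpless asymmetric epoxidation of its allylic alcohol (Ti(OiPr)4, D-(−)-diethyl tartrate, t-BuOOH, 4 Å molecular sieves, CH2Cl2, −20 °C) gives (3R,5S)-5-{[(2R,3R)-3-(hydroxymethyl)-2-methyloxiran-2-yl]methyl}-3-methyloxolan-2-one F6. Mitsunobu coupling of this epoxy alcohol with 7 (PPh3, DIAD, THF) gives 10 without any aqueous base.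

## Further compounds

F1 | step 4 | (5S)-5-[(2E)-4-hydroxy-2-methylbut-2-en-1-yl]oxolan-2-one | OC/C=C(\C)C[C@@H]1CCC(=O)O1
F2 | step 4 | (3R,5S)-5-[(2E)-4-hydroxy-2-methylbut-2-en-1-yl]-3-methyloxolan-2-one | OC/C=C(\C)C[C@@H]1C[C@@H](C)C(=O)O1
F3 | step 2 | (2E,5R)-6-hydroxy-3-methyl-5-[(phenylamino)oxy]hex-2-en-1-yl acetate | CC(=O)OC/C=C(\C)C[C@@H](ONc1ccccc1)CO
F4 | step 2 | (2E,5R)-5,6-dihydroxy-3-methylhex-2-en-1-yl acetate | CC(=O)OC/C=C(\C)C[C@@H](O)CO
F5 | step 2 | (2E,5R)-5-hydroxy-3-methyl-6-{[2,4,6-tri(propan-2-yl)benzenesulfonyl]oxy}hex-2-en-1-yl acetate | CC(=O)OC/C=C(\C)C[C@@H](O)COS(=O)(=O)c1c(C(C)C)cc(C(C)C)cc1C(C)C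
F6 | step 5 | (3R,5S)-5-{[(2R,3R)-3-(hydroxymethyl)-2-methyloxiran-2-yl]methyl}-3-methyloxolan-2-one | OC[C@H]1O[C@]1(C)C[C@@H]1C[C@@H](C)C(=O)O1
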